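# Total synthesis proposal for mycalazal 20

Locants used throughout: ring N1, C2 (bears CHO), C3, C4, C5. The chain runs C1' to C19', counted from C5.

## Analysis of the target

1. Mycalazal 20 (9) is a 2,5-disubstituted 1H-pyrrole with a formyl group on C2, hydrogen on N1, C3 and C4, and an unbranched nineteen-carbon chain on C5.
2. The chain has nine methylene groups (C1'–C9'), then three Z double bonds (C10'=C11', C13'=C14', C16'=C17') separated by the doubly allylic methylenes C12' and C15', then an ethyl end (C18'–C19').
3. There is no stereogenic carbon. The stereochemical content is the three Z geometries, which cannot control one another and lie far from the ring. Their isomers are practically inseparable, so they must arrive as a group and stay untouched.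
4. The sensitive sites are the C12' and C15' hydrogens (autoxidation, base-induced conjugation, Z/E scrambling by thiyl or iodine radicals), the π-excessive N–H pyrrole (acid, oxidants) and the aldehyde (nucleophiles, hydrides). Hydrogenation is excluded at every stage.
5. The difficulty is that C1'–C9' carries no functional group for a polar disconnection. In addition, a nineteen-carbon chain does not match the natural C18 acid when the ring–chain bond is made by polar chemistry.
6. The feature that the route exploits is that C3'–C19', seventeen carbons including all three Z alkenes, is atom for atom the C2–C18 segment of α-linolenic acid (1).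
7. The missing atoms C1' and C2' sit on C5, which is conjugated through C5=C4–C3=C2 with the formyl C=O. A vinyl group at C5, as in 6, is therefore the terminus of a through-ring vinylogous acceptor.

## Retrosynthetic reasoning

**Cut of C2'–C3' in 9.**
- The first cut is homolytic and lies inside the saturated tether. It gives the primary radical 7 (C3'–C19', with all three Z alkenes) and the vinylpyrrole 6 (ring, formyl group, C1' and C2'). The delocalised radical 8 is the link between them.
- The cut is placed here and not at C5–C1' for two reasons. Only here does the chain fragment have the exact carbon count and geometry of a bulk natural acid after loss of its carboxyl carbon. Only here is the other fragment a conjugated radical acceptor.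
- The gain is a last step that joins a C17 and a C7 fragment. It needs no protecting group and no redox adjustment afterwards, and no alkene has to be made.
- The forward reaction must form an sp3–sp3 bond at the vinyl terminus only and end by delivering one hydrogen to C1'. It must leave the doubly allylic hydrogens, the Z geometry, the N–H and the aldehyde alone.

**Cut of the C1–C2 bond of the acid (7 from 3, 3 from 1 and 2).**
- Radical 7 is traced back to the redox-active ester 3 by putting the carboxyl carbon back.
- Ester 3 is cut at its acyl–oxygen bond into 1 and 2.
- A reductive trigger (electron transfer into the phthalimide part of 3) is preferred to an oxidative one, because the pyrrole of 6 and the skipped triene are both oxidisable.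
- The forward esterification only has to be neutral and free of radicals.

**Cut of the exocyclic C5–C1' sp2–sp2 bond of 6.**
- Compound 6 is cut into the bromide 4 and the vinylboronate 5.
- This bond is made on a seven-carbon fragment before the valuable chain is present. The formyl group is already in place, so the ring never has to be formylated in the presence of the triene.
- The forward cross-coupling must tolerate the free N–H and must not polymerise the product.

## Alternatives that were turned down

**Alternative 1:** This is the textbook route.
- *Disconnection:* the ring–chain bond C5–C1' and the C2–CHO bond are cut, so the ring acts as the nucleophile twice.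
- *Forward key step:* 1 is lengthened by one carbon (reduction, sulfonate, cyanide displacement, hydrolysis) to the C19 acid A1. After activation of its carboxyl group, A1 acylates 1H-pyrrole A2 at an α-position to give the ketone A3. Deoxygenation of the carbonyl group to C1'H2 and a Vilsmeier–Haack formylation at the remaining α-position would end at 9.
- *Why turned down:*
  - Polar logic needs a chain of nineteen carbons with an electrophilic C1', while 1 has eighteen, so four steps are spent on one carbon.
  - The oxygen on C1' is introduced only to be removed, under hot hydride or strongly basic conditions that invite conjugation of the skipped triene.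
  - The ring is functionalised in two separate operations.
  - About eight linear steps all carry the sensitive triene.

**Alternative 2:**
- *Disconnection:* the double bond C10'=C11' is cut.
- *Forward key step:* a Z-selective Wittig reaction of the non-stabilised ylide from the phosphonium salt A4 with the aldehyde A5, followed by formylation of the ring to give 9.
- *Why turned down:*
  - It makes geometry that can be bought.
  - A4 holds two Z alkenes that must first be built by alkyne coupling and semi-hydrogenation.
  - The kinetic Z preference of a salt-free Wittig reaction is high but not complete. One E alkene in a C19 chain changes the polarity too little to be removed.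
  - The formyl group cannot be present during the olefination, because two aldehydes would compete. Formylation therefore has to follow on the complete triene.
  - The count exceeds ten steps.

**Alternative 3:** This makes one aromatic ring from another.
- *Disconnection:* the pyrrole ring and its formyl carbon are traced back to the six ring atoms of the pyridine N-oxide A6.
- *Forward key step:* 2-methylpyridine 1-oxide A7 is metalated at the methyl group and alkylated with linolenyl bromide A8, which takes two steps from 1. The methyl carbon becomes C1' and the carbon count fits. UV irradiation of A6 should then close an oxaziridine, expand it to a 1,2-oxazepine and contract that to the 2-formylpyrrole 9.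
- *Why turned down:*
  - The oxygen can migrate to either carbon next to nitrogen. Only migration to the unsubstituted C6 leads to 9, while migration to C2 places the chain on an exocyclic ketone. Nothing in A6 biases the choice.
  - Excited N-oxides also lose oxygen by atom transfer, and three nucleophilic alkenes sit in the same molecule.
  - UV light and triplet states threaten the Z geometry.
  - The route is linear, with four steps from 1, and puts its least efficient step last on the whole chain.

Key step: step 3

Assumption: 1 is used in its isomerically pure all-Z commercial grade, because the geometry of 9 is inherited and is not corrected later.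

## Route

Step 1
Reactants: 1 α-linolenic acid [(9Z,12Z,15Z)-octadeca-9,12,15-trienoic acid]; 2 N-hydroxyphthalimide
Product: 3 1,3-dioxoisoindolin-2-yl (9Z,12Z,15Z)-octadeca-9,12,15-trienoate (redox-active ester)
Conditions: DIC (1.1 equiv), DMAP (10 mol %), CH2Cl2, 0 °C to rt, argon, dark
Reagents that add atoms: none
Why: Steglich-type carbodiimide esterification, in which DIC activates the carboxyl group of 1 as the O-acylisourea and DMAP relays the acyl group to the N–OH oxygen of 2. The medium is neutral and free of radicals, so the skipped triene should pass unchanged; no stereocentre is formed.

Step 2
Reactants: 4 5-bromo-1H-pyrrole-2-carbaldehyde; 5 vinylboronic acid pinacol ester (2-ethenyl-4,4,5,5-tetramethyl-1,3,2-dioxaborolane)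
Product: 6 5-ethenyl-1H-pyrrole-2-carbaldehyde
Conditions: PdCl2(dppf) (5 mol %), K2CO3 (3 equiv), 1,4-dioxane/H2O 4:1, BHT (trace), 80 °C, argon
Reagents that add atoms: none
Why: Suzuki–Miyaura coupling, in which the conjugated formyl group activates the C5–Br bond of 4 towards oxidative addition to zerovalent palladium and the boronate formed from 5 and aqueous carbonate transfers the vinyl group. The formyl group lowers the electron density of the ring enough for 4 and 6 to be handled with free N–H, and the inhibitor together with prompt use guards 6 against polymerisation.

Step 3
Reactants: 3 redox-active ester of α-linolenic acid (1.5 equiv, in two portions); 6 5-ethenyl-1H-pyrrole-2-carbaldehyde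
Product: 9 mycalazal 20 [5-((10Z,13Z,16Z)-nonadeca-10,13,16-trien-1-yl)-1H-pyrrole-2-carbaldehyde], via heptadecatrienyl radical 7 (not isolated), via pyrrolylmethyl radical 8 (not isolated)
Conditions: Ru(bpy)3(PF6)2 (1 mol %), Hantzsch ester (diethyl 2,6-dimethyl-1,4-dihydropyridine-3,5-dicarboxylate, 1.5 equiv), degassed CH2Cl2 (0.2 M in 6), blue LEDs (450 nm), rt, argon
Reagents that add atoms: none
Why: Proposed new method: excited Ru(bpy)3(PF6)2 is quenched reductively by the Hantzsch ester, and the reduced complex passes one electron into the phthalimide unit of 3, whose radical anion breaks at the N–O bond and loses CO2 to give the primary radical 7. Radical 7 adds to the unsubstituted vinyl terminus of 6 (the future C2') and forms the C2'–C3' bond, because only this mode gives radical 8, which is delocalised over C1', the ring carbons C4 and C2 and the formyl oxygen. Radical 8 is closed by hydrogen-atom transfer from the Hantzsch ester or its radical cation (or by reduction and protonation), and quenching at a ring position would only give a non-aromatic tautomer that returns to the pyrrole, so all channels should meet in 9. The closest known reaction type is the reductive decarboxylative Giese addition of N-(acyloxy)phthalimides, established for fatty-acid esters with acrylates, enones and vinyl azines, while additions of the same radicals to styrenes are known with oxidative termination; new here is the acceptor, a vinyl group on a π-excessive N–H pyrrole that is activated only through the ring by the C2 formyl group. No ring is closed and no stereocentre is formed; the stereochemical task is retention of the three Z alkenes, secured by the absence of thiyl, iodine and metal hydride species and by a sensitiser triplet energy far below that of isolated alkenes. Chemoselectivity requires addition to 6 to outrun hydrogen abstraction by 7: the first alkene of 7 sits at its C8, so cyclisation would need a ring of eight or more members, the doubly allylic hydrogens are reachable only through large-ring transition states, and 6 is kept concentrated. The net reductive medium leaves the oxidisable pyrrole untouched, and the reduced ruthenium complex is too weak a reductant to turn the formyl group into a ketyl.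

## Compound list

1 | α-linolenic acid, (9Z,12Z,15Z)-octadeca-9,12,15-trienoic acid | CC/C=C\C/C=C\C/C=C\CCCCCCCC(=O)O | starting material
2 | N-hydroxyphthalimide | O=C1c2ccccc2C(=O)N1O | starting material
3 | 1,3-dioxoisoindolin-2-yl (9Z,12Z,15Z)-octadeca-9,12,15-trienoate | CC/C=C\C/C=C\C/C=C\CCCCCCCC(=O)ON1C(=O)c2ccccc2C1=O | intermediate
4 | 5-bromo-1H-pyrrole-2-carbaldehyde | O=Cc1ccc(Br)[nH]1 | starting material
5 | 2-ethenyl-4,4,5,5-tetramethyl-1,3,2-dioxaborolane | C=CB1OC(C)(C)C(C)(C)O1 | starting material
6 | 5-ethenyl-1H-pyrrole-2-carbaldehyde | C=Cc1ccc(C=O)[nH]1 | intermediate
7 | (8Z,11Z,14Z)-heptadeca-8,11,14-trien-1-yl radical | CC/C=C\C/C=C\C/C=C\CCCCCC[CH2] | intermediate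
8 | (10Z,13Z,16Z)-1-(5-formyl-1H-pyrrol-2-yl)nonadeca-10,13,16-trien-1-yl radical | CC/C=C\C/C=C\C/C=C\CCCCCCCC[CH]c1ccc(C=O)[nH]1 | intermediate
9 | mycalazal 20, 5-[(10Z,13Z,16Z)-nonadeca-10,13,16-trien-1-yl]-1H-pyrrole-2-carbaldehyde | CC/C=C\C/C=C\C/C=C\CCCCCCCCCc1ccc(C=O)[nH]1 | target

## Step count and risk

Total step count: 3. Longest linear sequence: 2 (step 1 then step 3, or step 2 then step 3).

**Step 3 (key step, proposed new method).**
- *What may go wrong:* the most likely failure is premature hydrogen transfer to radical 7 before the C–C bond forms, because the vinylpyrrole is only a styrene-like acceptor. A second failure is chain growth, in which the stabilised radical 8 adds to further acceptor because its own termination is slow. Acid released from the oxidised dihydropyridine could also start cationic oligomerisation of the vinylpyrrole.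
- *Fallback (known chemistry, sets out from 3, comes back at 9):* radical 7 is first caught by a classical Giese acceptor and the ring is built afterwards. Under the conditions of step 3, 3 and N-methoxy-N-methylacrylamide should give the Weinreb amide F1, whose amide carbon is the future C5. Addition of the Grignard reagent from 2-(2-bromoethyl)-1,3-dioxolane (THF, 0 °C) should give the keto acetal F2. NH4OAc in AcOH/THF/H2O at 60 °C unmasks the aldehyde and closes the ring by Paal–Knorr condensation to the 2-alkylpyrrole F3. Vilsmeier–Haack formylation (POCl3, DMF, 0 °C, then aq NaOAc) at the only free α-position leads to 9.

**Step 2.**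
- *What may go wrong:* the arylpalladium intermediate may undergo hydrodebromination by the acidic N–H and water, and the pyrrolide anion may bind the catalyst. The product may also polymerise thermally or by a radical path during heating and concentration.
- *Fallback (sets out from 3 and 4, comes back at 9, and avoids 6 altogether):* the two-carbon vinyl unit is placed on the chain instead of on the ring. Decarboxylative alkenylation of 3 with vinylzinc chloride (Ni(acac)2 10 mol %, 2,2'-bipyridine, THF/DMF, rt) should give the tetraene F4. One equivalent of 9-BBN-H (THF, 0 °C to rt) hydroborates only the monosubstituted alkene, to give the B-alkyl borane F5. A B-alkyl Suzuki–Miyaura coupling with 4 (PdCl2(dppf), Cs2CO3, DMF/THF/H2O, 50 °C) then closes the C5–C1' bond and gives 9.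

**Step 1.**
- *What may go wrong:* the doubly allylic positions may autoxidise during handling and chromatography. Acyl migration in the O-acylisourea may give an unreactive N-acylurea, and the activated ester may hydrolyse on silica.
- *Fallback (sets out from 1, comes back at 7 and so at 9):* activation is dropped, and the free acid 1 is decarboxylated directly by acridine photocatalysis (9-mesitylacridine 10 mol %, 400 nm LEDs, CH2Cl2, rt) in the presence of 6. Proton-coupled electron transfer within the hydrogen-bonded acid–acridine pair releases 7, and the acridinyl radical returns the hydrogen atom to 8. This redox-neutral variant makes no compound outside the list (entry F0).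

## Further compounds

F1 | step 3 | (11Z,14Z,17Z)-N-methoxy-N-methylicosa-11,14,17-trienamide | CC/C=C\C/C=C\C/C=C\CCCCCCCCCC(=O)N(C)OC
F2 | step 3 | (13Z,16Z,19Z)-1-(1,3-dioxolan-2-yl)docosa-13,16,19-trien-3-one | CC/C=C\C/C=C\C/C=C\CCCCCCCCCC(=O)CCC1OCCO1
F3 | step 3 | 2-[(10Z,13Z,16Z)-nonadeca-10,13,16-trien-1-yl]-1H-pyrrole | CC/C=C\C/C=C\C/C=C\CCCCCCCCCc1ccc[nH]1
F4 | step 2 | (10Z,13Z,16Z)-nonadeca-1,10,13,16-tetraene | C=CCCCCCCC/C=C\C/C=C\C/C=C\CC
F5 | step 2 | 9-[(10Z,13Z,16Z)-nonadeca-10,13,16-trien-1-yl]-9-borabicyclo[3.3.1]nonane | CC/C=C\C/C=C\C/C=C\CCCCCCCCCB1C2CCCC1CCC2
F0 | step 1 | none | none
A1 | alternative 1 | (10Z,13Z,16Z)-nonadeca-10,13,16-trienoic acid | CC/C=C\C/C=C\C/C=C\CCCCCCCCC(=O)O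
A2 | alternative 1 | 1H-pyrrole | c1cc[nH]c1
A3 | alternative 1 | (10Z,13Z,16Z)-1-(1H-pyrrol-2-yl)nonadeca-10,13,16-trien-1-one | CC/C=C\C/C=C\C/C=C\CCCCCCCCC(=O)c1ccc[nH]1
A4 | alternative 2 | [(3Z,6Z)-nona-3,6-dien-1-yl]triphenylphosphonium iodide | CC/C=C\C/C=C\CC[P+](c1ccccc1)(c1ccccc1)c1ccccc1.[I-]
A5 | alternative 2 | 10-(1H-pyrrol-2-yl)decanal | O=CCCCCCCCCCc1ccc[nH]1
A6 | alternative 3 | 2-[(10Z,13Z,16Z)-nonadeca-10,13,16-trien-1-yl]pyridine 1-oxide | CC/C=C\C/C=C\C/C=C\CCCCCCCCCc1cccc[n+]1[O-]
A7 | alternative 3 | 2-methylpyridine 1-oxide | Cc1cccc[n+]1[O-]
A8 | alternative 3 | (3Z,6Z,9Z)-18-bromooctadeca-3,6,9-triene (linolenyl bromide) | CC/C=C\C/C=C\C/C=C\CCCCCCCCBr
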